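**Plan**
1. Target numbering: C1 = C(OH)(CH2OBz), C2 = CHOH, C3 = CHOBz, C4=C5, C6 = CHOBz, C7 = exocyclic CH2.
2. Enabling feature: in the cyclohexene ring C1–C6, the C4=C5 bond lies γ,δ to exocyclic C7 (C7–C1–C6–C5=C4). With C7 as CHO the ring therefore holds a Claisen retron, and C7–C1–C2–C3–C4–C5 maps onto the six carbons of a hexose.
3. Cuts: the C1/C2 diol goes back to its acetonide and C7–OBz to CHO. A retro-[3,3] then cuts C1–C6 and ties the aldehyde O to C4, giving the dihydropyran O–C7=C1–C2–C3–C4 (a hexose 2-oxyglycal) with a (Z)-BzO–C6H=C5H arm on C4. Finally C7=C1 goes back to a thioglycoside and C6 to a one-carbon alkyne homologation.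
4. Forward: the pyranose ring of D-mannose is present from the start. The dioxolane (acetonide) is added, the chain grows by one carbon, two benzoates go on and the enol ether is unveiled. The cyclohexene closes last, in the same event that opens the temporary pyran ring; reduction, the third benzoate and acetonide removal finish the route.
5. Stereochemistry: C2 and C3 are mannose C3 and C4, untouched. Mannose C5 is consumed and relays its chirality suprafacially to quaternary C1. The Z enol benzoate and the enforced boat transition state set C6. Mannose C1 and C2 are erased, so the cis-2,3-diol sugar with its easy acetonide can be used.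

Key step: step 8

Remark on numbering: sugar numbering of the heptose chain maps onto target numbering as C1→C7, C2→C1, C3→C2, C4→C3, C5→C4, C6→C5, C7→C6.
Assumption: phenyl 1-thio-α-D-mannopyranoside 1 is taken as a commercial D-mannose derivative, and sulfoxide 8 is written without configuration at sulfur because either S-epimer loses sulfur in step 7.

Step 1
Reactants: 1 phenyl 1-thio-α-D-mannopyranoside
Product: 3 phenyl 2,3-O-isopropylidene-1-thio-α-D-mannopyranoside, via bis-acetonide 2 (not isolated)
Conditions: Me2C(OMe)2, p-TsOH·H2O (cat.), acetone, rt; then H2O, rt; Et3N quench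
Reagents that add atoms: 2,2-dimethoxypropane, COC(C)(C)OC
Why: Acid-catalysed transacetalisation (isopropylidene acetal formation) should first give the bis-acetonide, whose trans-fused 4,6-dioxane acetal is hydrolysed far faster than the cis-fused 2,3-dioxolane, so that brief aqueous acid leaves only the 2,3-acetonide and no stereocentre is touched.

Step 2
Reactants: 3 phenyl 2,3-O-isopropylidene-1-thio-α-D-mannopyranoside
Product: 4 phenyl 2,3-O-isopropylidene-1-thio-α-D-manno-hexodialdo-1,5-pyranoside
Conditions: TEMPO (0.2 equiv), PhI(OAc)2 (1.1 equiv), CH2Cl2, rt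
Reagents that add atoms: none
Why: TEMPO/PhI(OAc)2 oxoammonium oxidation is sterically selective for the primary C6 alcohol over the secondary C4 alcohol, stops at the aldehyde in the absence of water and tolerates aryl thioglycosides and acetonides.

Step 3
Reactants: 4 phenyl 2,3-O-isopropylidene-1-thio-α-D-manno-hexodialdo-1,5-pyranoside
Product: 5 phenyl 6,7-dideoxy-2,3-O-isopropylidene-1-thio-α-D-manno-hept-6-ynopyranoside
Conditions: MeC(O)C(N2)P(O)(OMe)2, K2CO3, MeOH, 0 °C → rt
Reagents that add atoms: dimethyl (1-diazo-2-oxopropyl)phosphonate (Ohira–Bestmann reagent), COP(=O)(OC)C(=[N+]=[N-])C(C)=O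
Why: Seyferth–Gilbert homologation in its Ohira–Bestmann form: methanolysis frees the diazomethylphosphonate anion, which adds to the aldehyde, loses phosphate and N2 and gives the terminal alkyne by 1,2-H shift of the alkylidene carbene, while C5 keeps its configuration because the equatorial aldehyde is also the more stable epimer.

Step 4
Reactants: 5 phenyl 6,7-dideoxy-2,3-O-isopropylidene-1-thio-α-D-manno-hept-6-ynopyranoside
Product: 6 phenyl 4-O-benzoyl-6,7-dideoxy-2,3-O-isopropylidene-1-thio-α-D-manno-hept-6-ynopyranoside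
Conditions: BzCl, pyridine, DMAP (cat.), CH2Cl2, 0 °C → rt
Reagents that add atoms: benzoyl chloride, O=C(Cl)c1ccccc1
Why: DMAP-catalysed O-acylation of the only free hydroxyl puts in the future C3 benzoate and removes the homopropargylic OH that could cyclise onto the alkyne in step 5.

Step 5
Reactants: 6 phenyl 4-O-benzoyl-6,7-dideoxy-2,3-O-isopropylidene-1-thio-α-D-manno-hept-6-ynopyranoside
Product: 7 phenyl (Z)-4,7-di-O-benzoyl-6-deoxy-2,3-O-isopropylidene-1-thio-α-D-manno-hept-6-enopyranoside
Conditions: PhCO2H, [Ru(η3-methallyl)2(dppb)] (cat.), toluene, 65 °C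
Reagents that add atoms: benzoic acid, OC(=O)c1ccccc1
Why: Ruthenium-catalysed anti-Markovnikov hydro-acyloxylation of a terminal alkyne: the alkyne tautomerises to a Ru vinylidene, benzoate attacks its electrophilic α-carbon and protonolysis releases the (Z)-enol ester, so that the future C6 benzoate and the alkene geometry that later defines C6 are set in one atom-economical step.

Step 6
Reactants: 7 phenyl (Z)-4,7-di-O-benzoyl-6-deoxy-2,3-O-isopropylidene-1-thio-α-D-manno-hept-6-enopyranoside
Product: 8 the S-oxide (glycosyl phenyl sulfoxide) of 7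
Conditions: mCPBA (1.0 equiv), CH2Cl2, −78 → −40 °C
Reagents that add atoms: 3-chloroperbenzoic acid, OOC(=O)c1cccc(Cl)c1
Why: Chemoselective sulfide-to-sulfoxide oxidation: the thioether is by far the most nucleophilic site, so one equivalent of peracid at low temperature should leave the electron-poor enol ester untouched, and the configuration at sulfur is irrelevant because sulfur is lost in step 7.

Step 7
Reactants: 8 the S-oxide of 7
Product: 9 (Z)-1,5-anhydro-4,7-di-O-benzoyl-6-deoxy-2,3-O-isopropylidene-D-arabino-hepta-1,6-dienitol (2-oxyglycal with a (Z)-2-benzoyloxyvinyl group on C5)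
Conditions: toluene, solid NaHCO3 (buffer), 110 °C
Reagents that add atoms: none
Why: Thermal sulfoxide syn-elimination (Ei): the axial α-sulfinyl group and H2 are cis on the manno ring, H2 is the only β-hydrogen and the ring oxygen weakens the anomeric C–S bond, so that the C1=C2 enol ether should form under neutral conditions that spare benzoates, enol ester and acetonide.

Step 8
Reactants: 9 (Z)-1,5-anhydro-4,7-di-O-benzoyl-6-deoxy-2,3-O-isopropylidene-D-arabino-hepta-1,6-dienitol
Product: 10 (1R,2S,3R,6R)-3,6-bis(benzoyloxy)-1,2-(isopropylidenedioxy)cyclohex-4-ene-1-carbaldehyde (target numbering; O1, O2 and O6 on one face, O3 and CHO on the other)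
Conditions: 1,2-Cl2C6H4 (degassed), BHT (cat.), base-washed sealed tube, 200–220 °C
Reagents that add atoms: none
Why: On heating, the allyl vinyl ether array C1=C2–O5–C5–C6=C7 of 9 (sugar numbering) undergoes a concerted suprafacial [3,3]-sigmatropic Claisen shift in which O5–C5 breaks, C2–C7 (target C1–C6) forms, C1 becomes the aldehyde and C5=C6 becomes the ring alkene (target C4=C5). The closest known reaction type is the thermal Claisen rearrangement of 2-vinyl-3,4-dihydro-2H-pyrans, which has been used on 5-vinylglycals as a sugar-to-carbocycle conversion; the two extra oxygens of 9 sit on the termini of the array (positions 1 and 6), where oxygen donors are known not to retard the shift. The cyclohexene closes transannularly: the vinyl terminus bonds to C2 across the dihydropyran through the only reachable geometry, a boat transition state shaped like bicyclo[2.2.2]octane with C2 and C5 as bridgeheads, so that the pyran is exchanged for the carbocycle in one ring-contracting event. Target C1 is controlled by mannose C5, because the arm on the β-face can reach only the β-face of C2, which leaves O2 cis to O3 and the formyl group trans to it, the same result that the cis-fused dioxolane demands. Target C6 is controlled by the alkene geometry, because in the boat the Z substituent on C7 eclipses C3 and therefore ends up cis to O2 on the new ring, as the target requires, whereas an E substituent would give the epimer. The step needs periselectivity, preserved Z geometry and freedom from acid-induced Ferrier-type ionisation, which are secured by the absence of any other [3,3] array or allylic ester in 9 (O3 is an acetal oxygen), by the radical inhibitor and base-washed glass, and by the acetonide, which ties O3 back from the incoming benzoyloxy group.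

Step 9
Reactants: 10 (1R,2S,3R,6R)-3,6-bis(benzoyloxy)-1,2-(isopropylidenedioxy)cyclohex-4-ene-1-carbaldehyde
Product: 11 (1R,2S,3R,6R)-1-(hydroxymethyl)-1,2-(isopropylidenedioxy)cyclohex-4-ene-3,6-diyl dibenzoate
Conditions: NaBH4, MeOH–CH2Cl2, −40 → 0 °C
Reagents that add atoms: none
Why: Borohydride 1,2-reduction of a non-enolisable aldehyde is much faster than attack on benzoates at low temperature, and any benzoyl shift from O6 to the new primary alkoxide is harmless because step 10 acylates whichever hydroxyl is free.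

Step 10
Reactants: 11 (1R,2S,3R,6R)-1-(hydroxymethyl)-1,2-(isopropylidenedioxy)cyclohex-4-ene-3,6-diyl dibenzoate
Product: 12 (1R,2S,3R,6R)-1-(benzoyloxymethyl)-1,2-(isopropylidenedioxy)cyclohex-4-ene-3,6-diyl dibenzoate
Conditions: BzCl, pyridine, DMAP (cat.), CH2Cl2, 0 °C → rt
Reagents that add atoms: benzoyl chloride, O=C(Cl)c1ccccc1
Why: DMAP-catalysed O-acylation of the neopentyl primary alcohol completes the tribenzoate while the diol stays masked.

Step 11
Reactants: 12 (1R,2S,3R,6R)-1-(benzoyloxymethyl)-1,2-(isopropylidenedioxy)cyclohex-4-ene-3,6-diyl dibenzoate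
Product: 13 (1S,2S,3R,6R)-1-(benzoyloxymethyl)-1,2-dihydroxycyclohex-4-ene-3,6-diyl dibenzoate (CNP0128482.1)
Conditions: TFA–H2O (9:1), CH2Cl2, 0 °C
Reagents that add atoms: none
Why: Acid hydrolysis of the isopropylidene acetal frees the cis-C1/C2 diol, while benzoates are stable to aqueous TFA, the acyloxy-flanked allylic positions ionise reluctantly and the low temperature suppresses acyl migration, so that no stereocentre is disturbed.

**Compound list**
1 | phenyl 1-thio-α-D-mannopyranoside | OC[C@H]1O[C@H](Sc2ccccc2)[C@@H](O)[C@@H](O)[C@@H]1O | starting material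
2 | phenyl 2,3:4,6-di-O-isopropylidene-1-thio-α-D-mannopyranoside | CC1(C)OC[C@H]2O[C@H](Sc3ccccc3)[C@H]4OC(C)(C)O[C@H]4[C@@H]2O1 | intermediate
3 | phenyl 2,3-O-isopropylidene-1-thio-α-D-mannopyranoside | OC[C@H]1O[C@H](Sc2ccccc2)[C@H]3OC(C)(C)O[C@H]3[C@@H]1O | intermediate
4 | phenyl 2,3-O-isopropylidene-1-thio-α-D-manno-hexodialdo-1,5-pyranoside | O=C[C@H]1O[C@H](Sc2ccccc2)[C@H]3OC(C)(C)O[C@H]3[C@@H]1O | intermediate
5 | phenyl 6,7-dideoxy-2,3-O-isopropylidene-1-thio-α-D-manno-hept-6-ynopyranoside | C#C[C@H]1O[C@H](Sc2ccccc2)[C@H]3OC(C)(C)O[C@H]3[C@@H]1O | intermediate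
6 | phenyl 4-O-benzoyl-6,7-dideoxy-2,3-O-isopropylidene-1-thio-α-D-manno-hept-6-ynopyranoside | C#C[C@H]1O[C@H](Sc2ccccc2)[C@H]3OC(C)(C)O[C@H]3[C@@H]1OC(=O)c4ccccc4 | intermediate
7 | phenyl (Z)-4,7-di-O-benzoyl-6-deoxy-2,3-O-isopropylidene-1-thio-α-D-manno-hept-6-enopyranoside | O=C(O/C=C\[C@H]1O[C@H](Sc2ccccc2)[C@H]3OC(C)(C)O[C@H]3[C@@H]1OC(=O)c4ccccc4)c5ccccc5 | intermediate
8 | S-oxide of 7 (either epimer at sulfur) | O=C(O/C=C\[C@H]1O[C@H](S(=O)c2ccccc2)[C@H]3OC(C)(C)O[C@H]3[C@@H]1OC(=O)c4ccccc4)c5ccccc5 | intermediate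
9 | (Z)-1,5-anhydro-4,7-di-O-benzoyl-6-deoxy-2,3-O-isopropylidene-D-arabino-hepta-1,6-dienitol | O=C(O/C=C\[C@H]1OC=C2OC(C)(C)O[C@H]2[C@@H]1OC(=O)c3ccccc3)c4ccccc4 | intermediate
10 | (1R,2S,3R,6R)-3,6-bis(benzoyloxy)-1,2-(isopropylidenedioxy)cyclohex-4-ene-1-carbaldehyde | O=C[C@]12OC(C)(C)O[C@H]1[C@H](OC(=O)c3ccccc3)C=C[C@H]2OC(=O)c4ccccc4 | intermediate
11 | (1R,2S,3R,6R)-1-(hydroxymethyl)-1,2-(isopropylidenedioxy)cyclohex-4-ene-3,6-diyl dibenzoate | OC[C@]12OC(C)(C)O[C@H]1[C@H](OC(=O)c3ccccc3)C=C[C@H]2OC(=O)c4ccccc4 | intermediate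
12 | (1R,2S,3R,6R)-1-(benzoyloxymethyl)-1,2-(isopropylidenedioxy)cyclohex-4-ene-3,6-diyl dibenzoate | O=C(OC[C@]12OC(C)(C)O[C@H]1[C@H](OC(=O)c3ccccc3)C=C[C@H]2OC(=O)c4ccccc4)c5ccccc5 | intermediate
13 | (1S,2S,3R,6R)-1-(benzoyloxymethyl)-1,2-dihydroxycyclohex-4-ene-3,6-diyl dibenzoate | O=C(OC[C@@]1(O)[C@H](OC(=O)c2ccccc2)C=C[C@@H](OC(=O)c2ccccc2)[C@@H]1O)c1ccccc1 | target

Total step count: 11. Longest linear sequence: 11.

**Steps most likely to fail**

Step 8.
- What may go wrong: the crowded boat transition state, with the Z benzoyloxy group pressed against C3/O3, may be reached only at temperatures where other processes compete. These are Z-to-E isomerisation followed by faster rearrangement to the wrong C6 configuration, acid-triggered ionisation of the enol acetal, and allylic benzoate shift in the product.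
- Fallback: an Ireland–Claisen ring contraction of the corresponding 1,5-lactone, whose silyl ketene acetal array rearranges at much lower temperature.
- It sets out from 6. NBS in aqueous acetone at −15 °C hydrolyses the thioglycoside to the free hept-6-ynopyranose F1, and Dess–Martin oxidation gives the 1,5-lactone F2.
- Hydro-acyloxylation as in step 5, now on a sulfur-free substrate, gives the (Z)-enol benzoate lactone F3. Soft enolisation with TBSOTf/Et3N gives the silyl ketene acetal F4.
- Warming F4 in toluene (60–110 °C) should contract it through the same boat to the silyl ester F5, and aqueous work-up gives the carboxylic acid F6.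
- i-BuOCOCl/N-methylmorpholine gives the mixed anhydride F7, and NaBH4 reduces this to 11, where the route is rejoined.

Step 7.
- What may go wrong: heterolysis of the anomeric C–S bond (sulfenate formation, anomerisation) or re-addition of the sulfenic acid to the new enol ether may outrun the Ei elimination.
- Fallback: a selenoxide syn-elimination, which runs at or below room temperature.
- It sets out from 8. Activation with Tf2O and 2,6-di-tert-butyl-4-methylpyridine at −78 °C (sulfoxide glycosylation conditions) and capture by benzeneselenol gives the phenyl α-selenomannoside F8.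
- H2O2 in CH2Cl2 with i-Pr2NH as buffer gives the selenoxide F9, which should eliminate on warming to room temperature and return to the route at 9.

Step 5.
- What may go wrong: coordination of the thioether to ruthenium may stall the catalyst, or the vinylidene pathway may lose regio- and stereocontrol next to the propargylic ring oxygen.
- Fallback: the C–O bond is made on a preformed Z alkenyl boron compound.
- It sets out from 6. Rhodium-catalysed trans-hydroboration with pinacolborane ([Rh(cod)Cl]2, P(i-Pr)3, Et3N) gives the (Z)-alkenylboronate F10, and KHF2 gives the potassium (Z)-alkenyltrifluoroborate F11.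
- Copper-catalysed oxidative Chan–Lam type coupling with benzoic acid under O2 should form the enol ester with retention of geometry and return to the route at 7.

**Further compounds**
F1 | step 8 | 4-O-benzoyl-6,7-dideoxy-2,3-O-isopropylidene-D-manno-hept-6-ynopyranose (anomeric mixture) | C#C[C@H]1OC(O)[C@H]2OC(C)(C)O[C@H]2[C@@H]1OC(=O)c3ccccc3
F2 | step 8 | 4-O-benzoyl-6,7-dideoxy-2,3-O-isopropylidene-D-manno-hept-6-ynono-1,5-lactone | C#C[C@H]1OC(=O)[C@H]2OC(C)(C)O[C@H]2[C@@H]1OC(=O)c3ccccc3
F3 | step 8 | (Z)-4,7-di-O-benzoyl-6-deoxy-2,3-O-isopropylidene-D-manno-hept-6-enono-1,5-lactone | O=C(O/C=C\[C@H]1OC(=O)[C@H]2OC(C)(C)O[C@H]2[C@@H]1OC(=O)c3ccccc3)c4ccccc4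
F4 | step 8 | tert-butyldimethylsilyl ketene acetal of F3 | O=C(O/C=C\[C@H]1OC(O[Si](C)(C)C(C)(C)C)=C2OC(C)(C)O[C@H]2[C@@H]1OC(=O)c3ccccc3)c4ccccc4
F5 | step 8 | tert-butyldimethylsilyl (1R,2S,3R,6R)-3,6-bis(benzoyloxy)-1,2-(isopropylidenedioxy)cyclohex-4-ene-1-carboxylate | CC(C)(C)[Si](C)(C)OC(=O)[C@]12OC(C)(C)O[C@H]1[C@H](OC(=O)c3ccccc3)C=C[C@H]2OC(=O)c4ccccc4
F6 | step 8 | (1R,2S,3R,6R)-3,6-bis(benzoyloxy)-1,2-(isopropylidenedioxy)cyclohex-4-ene-1-carboxylic acid | OC(=O)[C@]12OC(C)(C)O[C@H]1[C@H](OC(=O)c3ccccc3)C=C[C@H]2OC(=O)c4ccccc4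
F7 | step 8 | isobutyl carbonic mixed anhydride of F6 | CC(C)COC(=O)OC(=O)[C@]12OC(C)(C)O[C@H]1[C@H](OC(=O)c3ccccc3)C=C[C@H]2OC(=O)c4ccccc4
F8 | step 7 | phenyl (Z)-4,7-di-O-benzoyl-6-deoxy-2,3-O-isopropylidene-1-seleno-α-D-manno-hept-6-enopyranoside | O=C(O/C=C\[C@H]1O[C@H]([Se]c2ccccc2)[C@H]3OC(C)(C)O[C@H]3[C@@H]1OC(=O)c4ccccc4)c5ccccc5
F9 | step 7 | Se-oxide of F8 | O=C(O/C=C\[C@H]1O[C@H]([Se](=O)c2ccccc2)[C@H]3OC(C)(C)O[C@H]3[C@@H]1OC(=O)c4ccccc4)c5ccccc5
F10 | step 5 | (Z)-alkenyl pinacolboronate from 6 (Bpin on C7) | CC1(C)OB(/C=C\[C@H]2O[C@H](Sc3ccccc3)[C@H]4OC(C)(C)O[C@H]4[C@@H]2OC(=O)c5ccccc5)OC1(C)C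
F11 | step 5 | potassium (Z)-alkenyltrifluoroborate from F10 | [K+].F[B-](F)(F)/C=C\[C@H]1O[C@H](Sc2ccccc2)[C@H]3OC(C)(C)O[C@H]3[C@@H]1OC(=O)c4ccccc4
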